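Numbering: ring C1 (C=O), C2=C3, C4 (CH–OMe), C5, C6 (quaternary); side chain C7 (CH–CH3), C8 (CH–OH). Everything rests on disconnecting C3–C4. C6 of the cyclohexenone ring carries two CH2 arms, ring C5 and the allyl CH2; with C4 and the allyl CH as aldehyde carbons they are identical CH2–CHO groups on a non-stereogenic C6. A Nozaki–Hiyama–Kishi closure of the (Z)-β-iodoenone (C1–C3) onto one arm forms the ring and sets C4 and C6 in one operation, steered by the C7/C8 pair from a crotylboration. The precursor is an acyclic 3,3-disubstituted pentanedial carrying the iodoenone and the silylated side chain; the spare arm later becomes the allyl group.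

Key step: step 10

Assumption: the crotylborane made from (−)-Ipc2BOMe, the enantiomer derived from (+)-α-pinene, is taken to attack the Si face of the aldehyde, as is usual for this reagent; if the opposite sense were found, the antipodal borane would be used.
Atom labels C1–C8 are those of the target and are used for all intermediates.

Step 1
Reactants: 1 veratraldehyde; 2 cis-but-2-ene
Product: 7 (1S,2R)-1-(3,4-dimethoxyphenyl)-2-methylbut-3-en-1-ol, via crotylpotassium 3 (not isolated), via potassium crotylborate 4 (not isolated), via crotylborane 5 (not isolated), via borinate ester 6 (not isolated)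
Conditions: 2 (excess), KOtBu, n-BuLi, THF, −78 to −45 °C; (−)-Ipc2BOMe, −78 °C; BF3·OEt2; 1, −78 °C; then 3 M NaOH, 30% H2O2, reflux
Reagents that add atoms: none
Why: Brown asymmetric crotylboration: the (Z)-crotylborane reacts through a closed Zimmerman–Traxler chair, so the Z geometry is translated into the syn C7/C8 relationship, and the isopinocampheyl groups derived from (+)-α-pinene direct the allyl transfer to the Si face of the aldehyde, which sets C8 as S and C7 as R.

Step 2
Reactants: 7 (1S,2R)-1-(3,4-dimethoxyphenyl)-2-methylbut-3-en-1-ol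
Product: 9 (1S,2R)-1-(3,4-dimethoxyphenyl)-2-methylbutane-1,4-diol, via alkylborane 8 (not isolated)
Conditions: 9-BBN (2.2 equiv), THF, 0 °C to rt; then 3 M NaOH, 30% H2O2, 0 °C to rt
Reagents that add atoms: hydrogen peroxide, OO
Why: Anti-Markovnikov hydroboration–oxidation: 9-BBN places boron on the terminal carbon of the monosubstituted alkene and alkaline peroxide replaces it by hydroxyl with retention, without touching C7 or C8.

Step 3
Reactants: 9 (1S,2R)-1-(3,4-dimethoxyphenyl)-2-methylbutane-1,4-diol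
Product: 11 (4R,5S)-5-(3,4-dimethoxyphenyl)-4-methyloxolan-2-one (cis lactone), via lactol 10 (not isolated)
Conditions: TEMPO (2,2,6,6-tetramethylpiperidin-1-oxyl, 0.2 equiv), PhI(OAc)2 (2.5 equiv), CH2Cl2, rt
Reagents that add atoms: none
Why: TEMPO-catalysed oxidative lactonisation of a 1,4-diol: the oxoammonium salt oxidises the primary alcohol first, the aldehyde is trapped by the C8 hydroxyl as the lactol and this is oxidised to the γ-lactone, which shields the benzylic alcohol from oxidation and leaves C7 and C8 cis on the ring.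

Step 4
Reactants: 11 (4R,5S)-5-(3,4-dimethoxyphenyl)-4-methyloxolan-2-one; 12 allyl bromide (first equivalent)
Product: 14 (4R,5S)-5-(3,4-dimethoxyphenyl)-4-methyl-3,3-di(prop-2-en-1-yl)oxolan-2-one, via monoallyl lactone 13 (not isolated)
Conditions: LiN(iPr)2 (1.1 equiv), THF, −78 °C, then 12 (1.2 equiv), −78 to −20 °C; LiN(iPr)2 (1.3 equiv), DMPU, −78 °C, then 12 (1.5 equiv), −78 to 0 °C
Reagents that add atoms: allyl bromide (second equivalent of 12, for the second alkylation), C=CCBr
Why: Lactone enolate alkylation carried out twice in one flask, each round consuming one equivalent of allyl bromide: the first allyl group enters trans to the C7 methyl group and the second alkylation of the regenerated enolate makes C6 quaternary with two identical substituents, so no stereocontrol is required at C6.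

Step 5
Reactants: 14 (4R,5S)-5-(3,4-dimethoxyphenyl)-4-methyl-3,3-di(prop-2-en-1-yl)oxolan-2-one
Product: 15 (3R,4S)-4-(3,4-dimethoxyphenyl)-4-hydroxy-N-methoxy-N,3-dimethyl-2,2-di(prop-2-en-1-yl)butanamide
Conditions: MeNH(OMe)·HCl, AlMe3, CH2Cl2, 0 °C to rt; aq. KNaC4H4O6 (potassium sodium tartrate) work-up; crude product used at once
Reagents that add atoms: N,O-dimethylhydroxylamine hydrochloride, CNOC.Cl
Why: Weinreb aminolysis of a lactone: the aluminium amide formed from AlMe3 and the amine hydrochloride activates the carbonyl group, delivers the amine and holds the C8 oxygen as an aluminium alkoxide until work-up, which counters the tendency of the gem-diallyl hydroxy amide to close again.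

Step 6
Reactants: 15 (3R,4S)-4-(3,4-dimethoxyphenyl)-4-hydroxy-N-methoxy-N,3-dimethyl-2,2-di(prop-2-en-1-yl)butanamide
Product: 16 (3R,4S)-4-[tert-butyl(dimethyl)silyl]oxy-4-(3,4-dimethoxyphenyl)-N-methoxy-N,3-dimethyl-2,2-di(prop-2-en-1-yl)butanamide
Conditions: TBSOTf, 2,6-lutidine, CH2Cl2, −78 to 0 °C
Reagents that add atoms: tert-butyldimethylsilyl triflate, CC(C)(C)[Si](C)(C)OS(=O)(=O)C(F)(F)F
Why: Silyl ether formation with a silyl triflate and a hindered base, reactive enough for the congested benzylic alcohol, which removes the hydroxyl group that could re-form the lactone and later interfere with both aldehyde arms; C8 keeps its configuration because the C–O bond is not touched.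

Step 7
Reactants: 16 (3R,4S)-4-[tert-butyl(dimethyl)silyl]oxy-4-(3,4-dimethoxyphenyl)-N-methoxy-N,3-dimethyl-2,2-di(prop-2-en-1-yl)butanamide; 17 ethynylmagnesium bromide
Product: 18 (5R,6S)-6-[tert-butyl(dimethyl)silyl]oxy-6-(3,4-dimethoxyphenyl)-5-methyl-4,4-di(prop-2-en-1-yl)hex-1-yn-3-one
Conditions: 17 (0.5 M in THF, 4 equiv), THF, 0 °C to rt; quench into cold 1 M aq. NaHSO4
Reagents that add atoms: none
Why: Weinreb ketone synthesis: the slim alkynyl Grignard reagent adds once to the hindered amide, the chelated magnesium adduct survives until the acidic quench, and protonating the released amine at that point prevents its conjugate addition to the ynone.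

Step 8
Reactants: 18 (5R,6S)-6-[tert-butyl(dimethyl)silyl]oxy-6-(3,4-dimethoxyphenyl)-5-methyl-4,4-di(prop-2-en-1-yl)hex-1-yn-3-one
Product: 19 (1Z,5R,6S)-6-[tert-butyl(dimethyl)silyl]oxy-6-(3,4-dimethoxyphenyl)-1-iodo-5-methyl-4,4-di(prop-2-en-1-yl)hex-1-en-3-one
Conditions: LiI (1.5 equiv), AcOH (3 equiv), MeCN, rt, in the dark
Reagents that add atoms: lithium iodide, [Li+].[I-]
Why: Hydroiodination of an ynone: iodide adds in conjugate fashion and the allenolate is protonated anti to iodine, which gives the (Z)-β-iodoenone under kinetic control at room temperature while the isolated alkenes and the silyl ether do not react.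

Step 9
Reactants: 19 (1Z,5R,6S)-6-[tert-butyl(dimethyl)silyl]oxy-6-(3,4-dimethoxyphenyl)-1-iodo-5-methyl-4,4-di(prop-2-en-1-yl)hex-1-en-3-one
Product: 21 3-[(1S,2R)-1-[tert-butyl(dimethyl)silyl]oxy-1-(3,4-dimethoxyphenyl)propan-2-yl]-3-[(2Z)-3-iodoprop-2-enoyl]pentanedial, via tetraol 20 (not isolated)
Conditions: OsO4 (2 mol %), NaIO4 (5 equiv), 2,6-lutidine (4 equiv), 1,4-dioxane/H2O 3:1, rt; dried azeotropically and used without storage
Reagents that add atoms: osmium tetroxide, O=[Os](=O)(=O)=O; sodium periodate, [Na+].[O-][I](=O)(=O)=O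
Why: Lemieux–Johnson oxidative cleavage: OsO4 dihydroxylates the two electron-rich terminal alkenes far faster than the electron-poor iodoenone and periodate cleaves each diol to an aldehyde, 2,6-lutidine suppressing over-oxidation, so that C6 now carries two identical CH2–CHO arms.

Step 10
Reactants: 21 3-[(1S,2R)-1-[tert-butyl(dimethyl)silyl]oxy-1-(3,4-dimethoxyphenyl)propan-2-yl]-3-[(2Z)-3-iodoprop-2-enoyl]pentanedial
Product: 23 (4S,6R)-6-[(1S,2R)-1-[tert-butyl(dimethyl)silyl]oxy-1-(3,4-dimethoxyphenyl)propan-2-yl]-4-hydroxy-6-(2-oxoethyl)cyclohex-2-en-1-one, via alkenylchromium dichloride 22 (not isolated)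
Conditions: CrCl2 (8 equiv), NiCl2 (0.1 equiv), degassed DMSO/THF 3:1, 0.005 M, 21 added over 6 h, rt; quench with sat. aq. NH4Cl, extraction with EtOAc
Reagents that add atoms: none
Why: Zerovalent nickel, formed from NiCl2 by CrCl2, inserts into the C3–I bond, hands the alkenyl group to trivalent chromium with retention of the Z geometry, and the alkenylchromium adds to an aldehyde carbon through a four-centre transition state in which the aldehyde oxygen is bound to the same chromium atom. The closest known reaction type is the intramolecular Nozaki–Hiyama–Kishi addition of a (Z)-β-iodoenone to one tethered aldehyde, which gives 4-hydroxycyclohex-2-enones under neutral conditions; the choice between two diastereotopic aldehyde arms asked for here has no direct precedent and is the one real uncertainty of the route. The ring C1–C2=C3–C4–C5–C6 closes by 6-exo-trig attack of C3 on the carbonyl carbon C4. C4 is set by the half-chair of this closure, in which the oxygen must lie close to the enone plane to reach chromium (pseudo-equatorial) and the branched C7 group on C6 takes the other pseudo-equatorial site, so that O4 and C7 end up cis (Re-face attack, 4S). C6 is set by which arm enters the ring: with the bulky C8(OTBS)Ar branch of C7 turned away from the chromium-bound C1 carbonyl, the pro-S arm lies next to C7–H and the other next to C7–CH3, so the pro-S arm should close and give the target configuration. The step thus needs arm and face selectivity together; the face is secured by the chair, the arm only by the neighbouring C7 centre, and since each arm reaches the diequatorial chair through one carbonyl face only, a chiral oxazoline–sulfonamide ligand on chromium of the sense that favours the 4S carbinol can be added to reinforce the arm choice.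

Step 11
Reactants: 23 (4S,6R)-6-[(1S,2R)-1-[tert-butyl(dimethyl)silyl]oxy-1-(3,4-dimethoxyphenyl)propan-2-yl]-4-hydroxy-6-(2-oxoethyl)cyclohex-2-en-1-one
Product: 24 (4S,6R)-6-[(1S,2R)-1-[tert-butyl(dimethyl)silyl]oxy-1-(3,4-dimethoxyphenyl)propan-2-yl]-4-methoxy-6-(2-oxoethyl)cyclohex-2-en-1-one
Conditions: Me3OBF4, 1,8-bis(dimethylamino)naphthalene, 4 Å molecular sieves, CH2Cl2, 0 °C to rt
Reagents that add atoms: trimethyloxonium tetrafluoroborate, C[O+](C)C.F[B-](F)(F)F
Why: O-Alkylation with a trialkyloxonium salt in the presence of a non-nucleophilic proton scavenger, which methylates the secondary allylic alcohol without a base able to enolise the aldehyde or isomerise the 4-hydroxyenone and without breaking the C4–O bond, so C4 stays S.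

Step 12
Reactants: 24 (4S,6R)-6-[(1S,2R)-1-[tert-butyl(dimethyl)silyl]oxy-1-(3,4-dimethoxyphenyl)propan-2-yl]-4-methoxy-6-(2-oxoethyl)cyclohex-2-en-1-one
Product: 25 (4S,6S)-6-[(1S,2R)-1-[tert-butyl(dimethyl)silyl]oxy-1-(3,4-dimethoxyphenyl)propan-2-yl]-4-methoxy-6-(prop-2-en-1-yl)cyclohex-2-en-1-one
Conditions: Ph3PCH3Br, KN(SiMe3)2, THF, 0 °C; then 24, −78 to 0 °C
Reagents that add atoms: methyltriphenylphosphonium bromide, C[P+](c1ccccc1)(c1ccccc1)c1ccccc1.[Br-]
Why: Wittig methylenation: the unstabilised ylide attacks the unhindered aldehyde at low temperature much faster than the conjugated ketone on the quaternary carbon, turning the CH2–CHO arm into the allyl group without affecting C4 or C6.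

Step 13
Reactants: 25 (4S,6S)-6-[(1S,2R)-1-[tert-butyl(dimethyl)silyl]oxy-1-(3,4-dimethoxyphenyl)propan-2-yl]-4-methoxy-6-(prop-2-en-1-yl)cyclohex-2-en-1-one
Product: 26 (4S,6S)-6-[(1S,2R)-1-(3,4-dimethoxyphenyl)-1-hydroxypropan-2-yl]-4-methoxy-6-(prop-2-en-1-yl)cyclohex-2-en-1-one (CNP0138111.1)
Conditions: Bu4NF/AcOH (1:1), THF, rt
Reagents that add atoms: none
Why: Fluoride-mediated silyl ether cleavage buffered with acetic acid, which breaks the Si–O bond only and so leaves C8 untouched, the buffer keeping the 4-methoxyenone away from basic fluoride.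

Compound list
1 | veratraldehyde (3,4-dimethoxybenzaldehyde) | COc1ccc(C=O)cc1OC | starting material
2 | cis-but-2-ene | C/C=C\C | starting material
3 | (Z)-but-2-enylpotassium (crotylpotassium) | C/C=C\C[K] | intermediate
4 | potassium (Z)-but-2-enyl(methoxy)bis(isopinocampheyl)borate | [K+].C/C=C\C[B-](OC)([C@@H]1C[C@@H]2C[C@@H](C2(C)C)[C@H]1C)[C@@H]1C[C@@H]2C[C@@H](C2(C)C)[C@H]1C | intermediate
5 | (Z)-but-2-enylbis(isopinocampheyl)borane | C/C=C\CB([C@@H]1C[C@@H]2C[C@@H](C2(C)C)[C@H]1C)[C@@H]1C[C@@H]2C[C@@H](C2(C)C)[C@H]1C | intermediate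
6 | bis(isopinocampheyl)borinate ester of alcohol 7 | C=C[C@@H](C)[C@H](OB([C@@H]1C[C@@H]2C[C@@H](C2(C)C)[C@H]1C)[C@@H]1C[C@@H]2C[C@@H](C2(C)C)[C@H]1C)c1ccc(OC)c(OC)c1 | intermediate
7 | (1S,2R)-1-(3,4-dimethoxyphenyl)-2-methylbut-3-en-1-ol | C=C[C@@H](C)[C@H](O)c1ccc(OC)c(OC)c1 | intermediate
8 | B-alkyl-9-borabicyclo[3.3.1]nonane from 7 (boron on the terminal carbon) | C[C@H](CCB1C2CCCC1CCC2)[C@H](O)c3ccc(OC)c(OC)c3 | intermediate
9 | (1S,2R)-1-(3,4-dimethoxyphenyl)-2-methylbutane-1,4-diol | OCC[C@@H](C)[C@H](O)c1ccc(OC)c(OC)c1 | intermediate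
10 | (4R,5S)-5-(3,4-dimethoxyphenyl)-4-methyloxolan-2-ol (anomer mixture) | OC1C[C@@H](C)[C@H](O1)c2ccc(OC)c(OC)c2 | intermediate
11 | (4R,5S)-5-(3,4-dimethoxyphenyl)-4-methyloxolan-2-one | O=C1C[C@@H](C)[C@H](O1)c2ccc(OC)c(OC)c2 | intermediate
12 | allyl bromide | C=CCBr | starting material
13 | (3R,4R,5S)-5-(3,4-dimethoxyphenyl)-4-methyl-3-(prop-2-en-1-yl)oxolan-2-one | C=CC[C@@H]1[C@@H](C)[C@H](OC1=O)c2ccc(OC)c(OC)c2 | intermediate
14 | (4R,5S)-5-(3,4-dimethoxyphenyl)-4-methyl-3,3-di(prop-2-en-1-yl)oxolan-2-one | C=CCC1(CC=C)[C@@H](C)[C@H](OC1=O)c2ccc(OC)c(OC)c2 | intermediate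
15 | (3R,4S)-4-(3,4-dimethoxyphenyl)-4-hydroxy-N-methoxy-N,3-dimethyl-2,2-di(prop-2-en-1-yl)butanamide | C=CCC(CC=C)([C@@H](C)[C@H](O)c1ccc(OC)c(OC)c1)C(=O)N(C)OC | intermediate
16 | (3R,4S)-4-[tert-butyl(dimethyl)silyl]oxy-4-(3,4-dimethoxyphenyl)-N-methoxy-N,3-dimethyl-2,2-di(prop-2-en-1-yl)butanamide | C=CCC(CC=C)([C@@H](C)[C@H](O[Si](C)(C)C(C)(C)C)c1ccc(OC)c(OC)c1)C(=O)N(C)OC | intermediate
17 | ethynylmagnesium bromide | C#C[Mg]Br | starting material
18 | (5R,6S)-6-[tert-butyl(dimethyl)silyl]oxy-6-(3,4-dimethoxyphenyl)-5-methyl-4,4-di(prop-2-en-1-yl)hex-1-yn-3-one | C=CCC(CC=C)([C@@H](C)[C@H](O[Si](C)(C)C(C)(C)C)c1ccc(OC)c(OC)c1)C(=O)C#C | intermediate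
19 | (1Z,5R,6S)-6-[tert-butyl(dimethyl)silyl]oxy-6-(3,4-dimethoxyphenyl)-1-iodo-5-methyl-4,4-di(prop-2-en-1-yl)hex-1-en-3-one | C=CCC(CC=C)([C@@H](C)[C@H](O[Si](C)(C)C(C)(C)C)c1ccc(OC)c(OC)c1)C(=O)/C=C\I | intermediate
20 | tetraol from dihydroxylation of both allyl groups of 19 (mixture at the two new carbinol carbons) | OCC(O)CC(CC(O)CO)([C@@H](C)[C@H](O[Si](C)(C)C(C)(C)C)c1ccc(OC)c(OC)c1)C(=O)/C=C\I | intermediate
21 | 3-[(1S,2R)-1-[tert-butyl(dimethyl)silyl]oxy-1-(3,4-dimethoxyphenyl)propan-2-yl]-3-[(2Z)-3-iodoprop-2-enoyl]pentanedial | O=CCC(CC=O)([C@@H](C)[C@H](O[Si](C)(C)C(C)(C)C)c1ccc(OC)c(OC)c1)C(=O)/C=C\I | intermediate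
22 | (Z)-alkenylchromium dichloride from 21 (trivalent chromium on C3) | O=CCC(CC=O)([C@@H](C)[C@H](O[Si](C)(C)C(C)(C)C)c1ccc(OC)c(OC)c1)C(=O)/C=C\[Cr](Cl)Cl | intermediate
23 | (4S,6R)-6-[(1S,2R)-1-[tert-butyl(dimethyl)silyl]oxy-1-(3,4-dimethoxyphenyl)propan-2-yl]-4-hydroxy-6-(2-oxoethyl)cyclohex-2-en-1-one | O=CC[C@@]1([C@@H](C)[C@H](O[Si](C)(C)C(C)(C)C)c2ccc(OC)c(OC)c2)C[C@H](O)C=CC1=O | intermediate
24 | (4S,6R)-6-[(1S,2R)-1-[tert-butyl(dimethyl)silyl]oxy-1-(3,4-dimethoxyphenyl)propan-2-yl]-4-methoxy-6-(2-oxoethyl)cyclohex-2-en-1-one | O=CC[C@@]1([C@@H](C)[C@H](O[Si](C)(C)C(C)(C)C)c2ccc(OC)c(OC)c2)C[C@H](OC)C=CC1=O | intermediate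
25 | (4S,6S)-6-[(1S,2R)-1-[tert-butyl(dimethyl)silyl]oxy-1-(3,4-dimethoxyphenyl)propan-2-yl]-4-methoxy-6-(prop-2-en-1-yl)cyclohex-2-en-1-one | C=CC[C@@]1([C@@H](C)[C@H](O[Si](C)(C)C(C)(C)C)c2ccc(OC)c(OC)c2)C[C@H](OC)C=CC1=O | intermediate
26 | (4S,6S)-6-[(1S,2R)-1-(3,4-dimethoxyphenyl)-1-hydroxypropan-2-yl]-4-methoxy-6-(prop-2-en-1-yl)cyclohex-2-en-1-one | C=CC[C@@]1([C@@H](C)[C@H](O)c2ccc(OC)c(OC)c2)C[C@H](OC)C=CC1=O | target

Total step count: 13. Longest linear sequence: 13 steps (1 to 26).

Steps most likely to fail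

1. Step 10. The alkenylchromium may discriminate poorly between the two diastereotopic CH2–CHO arms, or close in part through the chair with axial oxygen, so that C6 and C4 isomers form together. Fallback (known chemistry): C6 is fixed before ring closure by making the two arms different. Setting out from lactone 11, deprotonation with LiN(iPr)2 and alkylation with prenyl bromide gives the trans prenyl lactone F1. A second deprotonation and allyl bromide 12, which enters anti to the C7 methyl group as is usual for β-substituted butyrolactone enolates, gives the allyl prenyl lactone F2 with C6 defined. The conditions of steps 5 to 8 then lead through the hydroxy Weinreb amide F3, its silyl ether F4 and the ynone F5 to the (Z)-iodoenone F6. mCPBA epoxidises only the electron-rich trisubstituted alkene to give the epoxide F7, and H5IO6 cleaves it to the monoaldehyde F8. An ordinary CrCl2/NiCl2 closure onto this single aldehyde gives the allyl hydroxy enone F9. Methylation as in step 11 returns to the route at 25.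

2. Step 5. The aluminium amide may open the hindered gem-diallyl lactone incompletely, or the hydroxy amide may close back to the lactone before it is silylated. Fallback: the ring is opened as a carboxylate, which cannot re-close. Setting out from 14, KOH in MeOH/H2O at reflux gives the potassium hydroxy carboxylate F10. The dried salt is treated with TBSOTf and 2,6-lutidine to give the silyl ether silyl ester F11, and K2CO3 in MeOH/H2O cleaves only the silyl ester to give the silyloxy acid F12. 1-Chloro-N,N,2-trimethylprop-1-en-1-amine converts it under neutral conditions into the acid chloride F13, and MeNH(OMe)·HCl with pyridine returns to the route at 16.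

3. Step 7. The amide carbonyl sits on a fully substituted carbon, and addition of the Grignard reagent may be too slow, with recovery of the amide or loss of its N-methoxy group. Fallback: the carbonyl is first reduced with hydride, the smallest nucleophile, and the alkyne is then added to an aldehyde. Setting out from 16, iBu2AlH in THF at −78 °C gives the aldehyde F14. Ethynylmagnesium bromide 17 adds to it to give the propargylic alcohol F15 as an inconsequential mixture of epimers, and Dess–Martin periodinane oxidises this to the ynone, which returns to the route at 18.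

Further compounds
F1 | step 10 | (3R,4R,5S)-5-(3,4-dimethoxyphenyl)-4-methyl-3-(3-methylbut-2-en-1-yl)oxolan-2-one | CC(C)=CC[C@@H]1[C@@H](C)[C@H](OC1=O)c2ccc(OC)c(OC)c2
F2 | step 10 | (3S,4R,5S)-5-(3,4-dimethoxyphenyl)-4-methyl-3-(3-methylbut-2-en-1-yl)-3-(prop-2-en-1-yl)oxolan-2-one | C=CC[C@]1(CC=C(C)C)[C@@H](C)[C@H](OC1=O)c2ccc(OC)c(OC)c2
F3 | step 10 | hydroxy Weinreb amide from F2, C6 bearing allyl and prenyl | C=CC[C@](CC=C(C)C)([C@@H](C)[C@H](O)c1ccc(OC)c(OC)c1)C(=O)N(C)OC
F4 | step 10 | tert-butyldimethylsilyl ether of F3 | C=CC[C@](CC=C(C)C)([C@@H](C)[C@H](O[Si](C)(C)C(C)(C)C)c1ccc(OC)c(OC)c1)C(=O)N(C)OC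
F5 | step 10 | ethynyl ketone from F4 | C=CC[C@](CC=C(C)C)([C@@H](C)[C@H](O[Si](C)(C)C(C)(C)C)c1ccc(OC)c(OC)c1)C(=O)C#C
F6 | step 10 | (Z)-β-iodoenone from F5 | C=CC[C@](CC=C(C)C)([C@@H](C)[C@H](O[Si](C)(C)C(C)(C)C)c1ccc(OC)c(OC)c1)C(=O)/C=C\I
F7 | step 10 | epoxide of the prenyl alkene of F6 (mixture at the epoxide carbon) | C=CC[C@](CC1OC1(C)C)([C@@H](C)[C@H](O[Si](C)(C)C(C)(C)C)c2ccc(OC)c(OC)c2)C(=O)/C=C\I
F8 | step 10 | (3S)-3-[(1S,2R)-1-[tert-butyl(dimethyl)silyl]oxy-1-(3,4-dimethoxyphenyl)propan-2-yl]-3-[(2Z)-3-iodoprop-2-enoyl]hex-5-enal | C=CC[C@](CC=O)([C@@H](C)[C@H](O[Si](C)(C)C(C)(C)C)c1ccc(OC)c(OC)c1)C(=O)/C=C\I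
F9 | step 10 | (4S,6S)-6-[(1S,2R)-1-[tert-butyl(dimethyl)silyl]oxy-1-(3,4-dimethoxyphenyl)propan-2-yl]-4-hydroxy-6-(prop-2-en-1-yl)cyclohex-2-en-1-one | C=CC[C@@]1([C@@H](C)[C@H](O[Si](C)(C)C(C)(C)C)c2ccc(OC)c(OC)c2)C[C@H](O)C=CC1=O
F10 | step 5 | potassium (3R,4S)-4-(3,4-dimethoxyphenyl)-4-hydroxy-3-methyl-2,2-di(prop-2-en-1-yl)butanoate | C=CCC(CC=C)([C@@H](C)[C@H](O)c1ccc(OC)c(OC)c1)C(=O)[O-].[K+]
F11 | step 5 | tert-butyldimethylsilyl (3R,4S)-4-[tert-butyl(dimethyl)silyl]oxy-4-(3,4-dimethoxyphenyl)-3-methyl-2,2-di(prop-2-en-1-yl)butanoate | C=CCC(CC=C)([C@@H](C)[C@H](O[Si](C)(C)C(C)(C)C)c1ccc(OC)c(OC)c1)C(=O)O[Si](C)(C)C(C)(C)C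
F12 | step 5 | (3R,4S)-4-[tert-butyl(dimethyl)silyl]oxy-4-(3,4-dimethoxyphenyl)-3-methyl-2,2-di(prop-2-en-1-yl)butanoic acid | C=CCC(CC=C)([C@@H](C)[C@H](O[Si](C)(C)C(C)(C)C)c1ccc(OC)c(OC)c1)C(=O)O
F13 | step 5 | acid chloride of F12 | C=CCC(CC=C)([C@@H](C)[C@H](O[Si](C)(C)C(C)(C)C)c1ccc(OC)c(OC)c1)C(=O)Cl
F14 | step 7 | (3R,4S)-4-[tert-butyl(dimethyl)silyl]oxy-4-(3,4-dimethoxyphenyl)-3-methyl-2,2-di(prop-2-en-1-yl)butanal | C=CCC(CC=C)([C@@H](C)[C@H](O[Si](C)(C)C(C)(C)C)c1ccc(OC)c(OC)c1)C=O
F15 | step 7 | (5R,6S)-6-[tert-butyl(dimethyl)silyl]oxy-6-(3,4-dimethoxyphenyl)-5-methyl-4,4-di(prop-2-en-1-yl)hex-1-yn-3-ol (mixture at C3) | C#CC(O)C(CC=C)(CC=C)[C@@H](C)[C@H](O[Si](C)(C)C(C)(C)C)c1ccc(OC)c(OC)c1
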